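## Retrosynthetic overview

1. Lepadin H comes from Boc/MOM removal of the ester made by Mitsunobu inversion at C3 of an all-cis N-Boc decahydroquinolin-3-ol with (2E,4E)-octa-2,4-dienoic acid (hexenal + malonic acid).
2. The all-cis decahydroquinolinol comes from face-selective hydrogenation of a 5-alkyl-2-methyl-5,6,7,8-tetrahydroquinolin-3-ol; the C5 centre relays to C2, C3, C4a and C8a.
3. The pyridinol comes from ring expansion of a 2-acetyl-4,5,6,7-tetrahydrobenzofuran with ammonia (furan to 3-hydroxypyridine).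
4. The acetylfuran comes from acylation of a (4S)-4-alkyl-tetrahydrobenzofuran, made by asymmetric hydrogenation of the product of a B-alkyl Suzuki coupling (enol triflate + alkene from (R)-epoxypentane and allylMgBr).
5. Ring order: carbocycle (ring B, bought as cyclohexane-1,3-dione), then furan (Feist–Benary), then the N-ring by ring expansion, then saturation.

Assumption: lepadin numbering (N1, C2 … C8a, side chain C1′–C8′) is used for quinolines and benzofuran numbering for furans; (R)-1,2-epoxypentane and 50% aqueous chloroacetaldehyde are bought.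

## Route

Step 1
Reactants: 1 cyclohexane-1,3-dione; 2 chloroacetaldehyde
Product: 4 6,7-dihydro-1-benzofuran-4(5H)-one, via hydroxydihydrofuranone adduct 3 (not isolated)
Conditions: 2 (50% aq), NaHCO3, H2O, 0 °C → rt; then H2SO4 (pH 1), EtOAc, rt
Reagents that add atoms: none
Why: Feist–Benary furan annulation, in which the dione C2 adds to the aldehyde, the enol oxygen displaces chloride and acid dehydrates 3 to the furan fused to the future ring B.

Step 2
Reactants: 4 6,7-dihydro-1-benzofuran-4(5H)-one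
Product: 6 6,7-dihydro-1-benzofuran-4-yl trifluoromethanesulfonate, via lithium enolate 5 (not isolated)
Conditions: LiN(SiMe3)2, THF, −78 °C; PhNTf2, −78 → 0 °C; aq NH4Cl
Reagents that add atoms: N-phenylbis(trifluoromethanesulfonimide) O=S(=O)(N(c1ccccc1)S(=O)(=O)C(F)(F)F)C(F)(F)F; LiN(SiMe3)2 [Li]N([Si](C)(C)C)[Si](C)(C)C (lithium only in 5)
Why: Kinetic enolisation at the only α-CH2 followed by O-triflation gives the enol triflate needed for cross-coupling.

Step 3
Reactants: 7 (2R)-2-propyloxirane; 8 allylmagnesium bromide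
Product: 10 (5R)-5-(methoxymethoxy)oct-1-ene, via bromomagnesium alkoxide 9 (not isolated)
Conditions: CuI (5 mol %), THF, −40 → 0 °C; then MOMCl, n-Bu4NI (cat.), DMPU, 0 °C → rt
Reagents that add atoms: chloromethyl methyl ether COCCl
Why: Copper-catalysed Grignard opening at the unsubstituted epoxide carbon leaves the C–O stereocentre untouched (it becomes C5′, R), and the alkoxide is etherified in the same flask (Williamson-type MOM protection).

Step 4
Reactants: 10 (5R)-5-(methoxymethoxy)oct-1-ene; 6 6,7-dihydro-1-benzofuran-4-yl trifluoromethanesulfonate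
Product: 12 4-[(5R)-5-(methoxymethoxy)octyl]-6,7-dihydro-1-benzofuran, via alkylborane 11 (not isolated)
Conditions: 9-BBN-H (0.5 M in THF), rt; then 6, PdCl2(dppf) (5 mol %), aq K3PO4, THF/DMF, 60 °C
Reagents that add atoms: 9-borabicyclo[3.3.1]nonane B1C2CCCC1CCC2 (boron only in 11)
Why: Anti-Markovnikov hydroboration followed by B-alkyl Suzuki–Miyaura coupling (oxidative addition of the enol triflate to zerovalent palladium) forms the C5–C1′ bond with no β-hydride loss.

Step 5
Reactants: 12 4-[(5R)-5-(methoxymethoxy)octyl]-6,7-dihydro-1-benzofuran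
Product: 13 (4S)-4-[(5R)-5-(methoxymethoxy)octyl]-4,5,6,7-tetrahydro-1-benzofuran
Conditions: [Ir(cod)(L*)][B(C6H3(CF3)2)4] (1 mol %; L* = ThrePHOX-type phosphinite–oxazoline, the enantiomer that gives 4S, assigned on the 4-methyl model), H2 (20 bar), CH2Cl2, rt
Reagents that add atoms: none
Why: Proposed new method: iridium-catalysed asymmetric hydrogenation of a furan-annulated endocyclic trisubstituted alkene (a 4-alkyl-6,7-dihydrobenzofuran), a substrate class on which it has not been shown; the closest known reaction is the Ir–phosphinooxazoline hydrogenation of 1-alkyl-3,4-dihydronaphthalenes, and the reasoning is that the cationic iridium dihydride needs no coordinating group, the planar furan takes the role of the aryl ring that fixes the alkene in the ligand quadrants so that H2 adds to one enantioface and sets the 4S centre (future C5), while the aromatic furan with its tetrasubstituted C3a=C7a bond is not reduced at 20 bar and room temperature.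

Step 6
Reactants: 13 (4S)-4-[(5R)-5-(methoxymethoxy)octyl]-4,5,6,7-tetrahydro-1-benzofuran; 14 N-methoxy-N-methylacetamide
Product: 16 1-[(4S)-4-[(5R)-5-(methoxymethoxy)octyl]-4,5,6,7-tetrahydro-1-benzofuran-2-yl]ethan-1-one, via furyllithium 15 (not isolated)
Conditions: n-BuLi, THF, −78 → 0 °C; then 14, −78 °C → rt; aq NH4Cl
Reagents that add atoms: n-butyllithium [Li]CCCC (lithium only in 15)
Why: Lithiation of the only free furan α-position followed by Weinreb ketone synthesis installs the acetyl group (future C2 and its methyl) without over-addition.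

Step 7
Reactants: 16 1-[(4S)-4-[(5R)-5-(methoxymethoxy)octyl]-4,5,6,7-tetrahydro-1-benzofuran-2-yl]ethan-1-one; 17 ammonia
Product: 18 (5S)-5-[(5R)-5-(methoxymethoxy)octyl]-2-methyl-5,6,7,8-tetrahydroquinolin-3-ol
Conditions: 25% aq NH3, NH4Cl (0.3 equiv), EtOH, 165 °C, sealed autoclave, 16 h
Reagents that add atoms: none
Why: Ring expansion of a 2-acylfuran to a 3-hydroxypyridine (addition of NH3 at C7a, furan C–O ring opening, ring closure of nitrogen onto the acetyl carbonyl, loss of water, as in the industrial 5-methyl-2-propionylfuran to 2-ethyl-6-methylpyridin-3-ol process) turns the five-membered O-ring into the six-membered N-ring with the furan oxygen as the C3 hydroxyl and leaves the non-acidic C5 centre untouched.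

Step 8
Reactants: 18 (5S)-5-[(5R)-5-(methoxymethoxy)octyl]-2-methyl-5,6,7,8-tetrahydroquinolin-3-ol
Product: 20 tert-butyl (2S,3S,4aS,5S,8aR)-3-hydroxy-5-[(5R)-5-(methoxymethoxy)octyl]-2-methyloctahydroquinoline-1(2H)-carboxylate, via amino alcohol 19 (not isolated)
Conditions: H2 (50 bar), 5% Rh/Al2O3, EtOH, 60 °C; then Boc2O, 40 °C
Reagents that add atoms: di-tert-butyl dicarbonate CC(C)(C)OC(=O)OC(=O)OC(C)(C)C
Why: Heterogeneous pyridine hydrogenation delivers all ring hydrogens syn from the face opposite the pseudo-axial C5 chain (A(1,3) strain with C4–H), which sets 2S, 3S, 4aS and 8aR all cis to H5, and the hindered NH is then capped as the carbamate.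

Step 9
Reactants: 21 (2E)-hex-2-enal; 22 malonic acid
Product: 23 (2E,4E)-octa-2,4-dienoic acid
Conditions: pyridine, piperidine (cat.), 90 °C
Reagents that add atoms: none
Why: Knoevenagel–Doebner condensation with in situ decarboxylation gives the thermodynamic E,E-dienoic acid.

Step 10
Reactants: 20 tert-butyl (2S,3S,4aS,5S,8aR)-3-hydroxy-5-[(5R)-5-(methoxymethoxy)octyl]-2-methyloctahydroquinoline-1(2H)-carboxylate; 23 (2E,4E)-octa-2,4-dienoic acid
Product: 24 tert-butyl (2S,3R,4aS,5S,8aR)-5-[(5R)-5-(methoxymethoxy)octyl]-2-methyl-3-{[(2E,4E)-octa-2,4-dienoyl]oxy}octahydroquinoline-1(2H)-carboxylate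
Conditions: PPh3, DIAD, toluene, 0 °C → rt
Reagents that add atoms: none
Why: Mitsunobu esterification, in which SN2 attack of the carboxylate on the oxyphosphonium inverts C3 from S to R and gives the 2,3-trans ester while the MOM-protected C5′ oxygen and the carbamate nitrogen cannot compete.

Step 11
Reactants: 24 tert-butyl (2S,3R,4aS,5S,8aR)-5-[(5R)-5-(methoxymethoxy)octyl]-2-methyl-3-{[(2E,4E)-octa-2,4-dienoyl]oxy}octahydroquinoline-1(2H)-carboxylate
Product: 25 lepadin H
Conditions: HCl (4 M in 1,4-dioxane), MeOH (10 equiv), 0 °C → rt; then aq NaHCO3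
Reagents that add atoms: none
Why: Acidolysis removes the Boc group (as CO2 and isobutene) and the MOM acetal (as dimethoxymethane) without touching any stereocentre or the dienoate ester.

## Compound list

1 | cyclohexane-1,3-dione | O=C1CCCC(=O)C1 | starting material
2 | chloroacetaldehyde | O=CCCl | starting material
3 | 3-hydroxy-2,3,6,7-tetrahydro-1-benzofuran-4(5H)-one (racemic, not isolated) | O=C1CCCC2=C1C(O)CO2 | intermediate
4 | 6,7-dihydro-1-benzofuran-4(5H)-one | O=C1CCCc2occc21 | intermediate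
5 | lithium 6,7-dihydro-1-benzofuran-4-olate (not isolated) | [Li]OC1=CCCc2occc21 | intermediate
6 | 6,7-dihydro-1-benzofuran-4-yl trifluoromethanesulfonate | O=S(=O)(OC1=CCCc2occc21)C(F)(F)F | intermediate
7 | (2R)-2-propyloxirane [(R)-1,2-epoxypentane] | CCC[C@@H]1CO1 | starting material
8 | allylmagnesium bromide | C=CC[Mg]Br | starting material
9 | bromomagnesium (4R)-oct-7-en-4-olate (not isolated) | C=CCC[C@H](O[Mg]Br)CCC | intermediate
10 | (5R)-5-(methoxymethoxy)oct-1-ene | C=CCC[C@H](OCOC)CCC | intermediate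
11 | 9-[(5R)-5-(methoxymethoxy)octyl]-9-borabicyclo[3.3.1]nonane (not isolated) | CCC[C@@H](OCOC)CCCCB1C2CCCC1CCC2 | intermediate
12 | 4-[(5R)-5-(methoxymethoxy)octyl]-6,7-dihydro-1-benzofuran | CCC[C@@H](OCOC)CCCCC1=CCCc2occc21 | intermediate
13 | (4S)-4-[(5R)-5-(methoxymethoxy)octyl]-4,5,6,7-tetrahydro-1-benzofuran | CCC[C@@H](OCOC)CCCC[C@H]1CCCc2occc21 | intermediate
14 | N-methoxy-N-methylacetamide | CC(=O)N(C)OC | starting material
15 | [(4S)-4-[(5R)-5-(methoxymethoxy)octyl]-4,5,6,7-tetrahydro-1-benzofuran-2-yl]lithium (not isolated) | CCC[C@@H](OCOC)CCCC[C@H]1CCCc2oc([Li])cc21 | intermediate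
16 | 1-[(4S)-4-[(5R)-5-(methoxymethoxy)octyl]-4,5,6,7-tetrahydro-1-benzofuran-2-yl]ethan-1-one | CCC[C@@H](OCOC)CCCC[C@H]1CCCc2oc(C(C)=O)cc21 | intermediate
17 | ammonia | N | starting material
18 | (5S)-5-[(5R)-5-(methoxymethoxy)octyl]-2-methyl-5,6,7,8-tetrahydroquinolin-3-ol | CCC[C@@H](OCOC)CCCC[C@H]1CCCc2nc(C)c(O)cc21 | intermediate
19 | (2S,3S,4aS,5S,8aR)-5-[(5R)-5-(methoxymethoxy)octyl]-2-methyldecahydroquinolin-3-ol (not isolated) | O[C@H]1C[C@H]2[C@@H](CCCC[C@H](OCOC)CCC)CCC[C@H]2N[C@H]1C | intermediate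
20 | tert-butyl (2S,3S,4aS,5S,8aR)-3-hydroxy-5-[(5R)-5-(methoxymethoxy)octyl]-2-methyloctahydroquinoline-1(2H)-carboxylate | O[C@H]1C[C@H]2[C@@H](CCCC[C@H](OCOC)CCC)CCC[C@H]2N(C(=O)OC(C)(C)C)[C@H]1C | intermediate
21 | (2E)-hex-2-enal | CCC/C=C/C=O | starting material
22 | malonic acid | OC(=O)CC(=O)O | starting material
23 | (2E,4E)-octa-2,4-dienoic acid | CCC/C=C/C=C/C(=O)O | intermediate
24 | tert-butyl (2S,3R,4aS,5S,8aR)-5-[(5R)-5-(methoxymethoxy)octyl]-2-methyl-3-{[(2E,4E)-octa-2,4-dienoyl]oxy}octahydroquinoline-1(2H)-carboxylate | CCC/C=C/C=C/C(=O)O[C@@H]1C[C@H]2[C@@H](CCCC[C@H](OCOC)CCC)CCC[C@H]2N(C(=O)OC(C)(C)C)[C@H]1C | intermediate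
25 | lepadin H, (2S,3R,4aS,5S,8aR)-5-[(5R)-5-hydroxyoctyl]-2-methyldecahydroquinolin-3-yl (2E,4E)-octa-2,4-dienoate | CCC/C=C/C=C/C(=O)O[C@@H]1C[C@H]2[C@@H](CCCC[C@H](O)CCC)CCC[C@H]2N[C@H]1C | target

## Step count and risks

Total steps: 11. Longest linear sequence: 9 (steps 1, 2, 4, 5, 6, 7, 8, 10, 11).

**Step 5 (the new asymmetric hydrogenation).** Risks are low ee, acid-promoted isomerisation or oligomerisation of the vinylfuran by the iridium hydride, and over-reduction of the furan. The fallback uses only known chemistry, sets out from 1 and 11 and comes back at 13. Dione 1 with Tf2O and pyridine gives 3-oxocyclohex-1-en-1-yl trifluoromethanesulfonate F1. B-alkyl Suzuki coupling of F1 with alkylborane 11 (PdCl2(dppf), K3PO4) gives 3-[(5R)-5-(methoxymethoxy)octyl]cyclohex-2-en-1-one F2. Copper hydride asymmetric conjugate reduction (Cu(OAc)2, DTBM-SEGPHOS enantiomer that gives 3S, polymethylhydrosiloxane) with trapping of the enolate by allyl bromide and n-Bu4N[Ph3SiF2] gives (2R,3S)-3-[(5R)-5-(methoxymethoxy)octyl]-2-(prop-2-en-1-yl)cyclohexan-1-one F3. Ozonolysis (O3, then Me2S) gives 2-[(1R,2S)-2-[(5R)-5-(methoxymethoxy)octyl]-6-oxocyclohexyl]acetaldehyde F4. Paal–Knorr cyclodehydration (pyridinium p-toluenesulfonate, toluene, 80 °C) erases the C2 centre and gives 13.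

**Step 7 (ring expansion at 165 °C).** Risks are slow attack at the dialkyl-substituted C7a and condensation at the activated C7 methylene. The fallback runs the ring expansion oxidatively, sets out from 16 and comes back at 18. Reductive amination of 16 (NH3 in EtOH, Ti(OiPr)4, then NaBH4) gives 1-[(4S)-4-[(5R)-5-(methoxymethoxy)octyl]-4,5,6,7-tetrahydro-1-benzofuran-2-yl]ethan-1-amine F5 as both epimers at the new centre, which does not matter because that carbon becomes aromatic. Buffered NBS oxidation (NaHCO3, THF/H2O, 0 °C), then AcOH at 40 °C, opens the furan, closes the free amine onto the enedione and dehydrates to 18. This is the known furfurylamine to 3-pyridinol oxidation.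

**Step 10 (Mitsunobu inversion at the hindered C3 alcohol).** Risks are elimination and low conversion with a weakly acidic dienoic acid. The fallback separates activation from displacement, sets out from 20 and 23 and comes back at 24. Alcohol 20 with chloromethanesulfonyl chloride and pyridine gives tert-butyl (2S,3S,4aS,5S,8aR)-3-{[(chloromethyl)sulfonyl]oxy}-5-[(5R)-5-(methoxymethoxy)octyl]-2-methyloctahydroquinoline-1(2H)-carboxylate F6. Acid 23 with Cs2CO3 gives cesium (2E,4E)-octa-2,4-dienoate F7. F6 and F7 with 18-crown-6 in toluene at 80 °C give 24 by SN2 inversion.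

Further compounds

F1 | step 5 | 3-oxocyclohex-1-en-1-yl trifluoromethanesulfonate | O=C1C=C(OS(=O)(=O)C(F)(F)F)CCC1
F2 | step 5 | 3-[(5R)-5-(methoxymethoxy)octyl]cyclohex-2-en-1-one | CCC[C@@H](OCOC)CCCCC1=CC(=O)CCC1
F3 | step 5 | (2R,3S)-3-[(5R)-5-(methoxymethoxy)octyl]-2-(prop-2-en-1-yl)cyclohexan-1-one | CCC[C@@H](OCOC)CCCC[C@H]1CCCC(=O)[C@@H]1CC=C
F4 | step 5 | 2-[(1R,2S)-2-[(5R)-5-(methoxymethoxy)octyl]-6-oxocyclohexyl]acetaldehyde | CCC[C@@H](OCOC)CCCC[C@H]1CCCC(=O)[C@@H]1CC=O
F5 | step 7 | 1-[(4S)-4-[(5R)-5-(methoxymethoxy)octyl]-4,5,6,7-tetrahydro-1-benzofuran-2-yl]ethan-1-amine (both epimers at the amine carbon) | CCC[C@@H](OCOC)CCCC[C@H]1CCCc2oc(C(C)N)cc21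
F6 | step 10 | tert-butyl (2S,3S,4aS,5S,8aR)-3-{[(chloromethyl)sulfonyl]oxy}-5-[(5R)-5-(methoxymethoxy)octyl]-2-methyloctahydroquinoline-1(2H)-carboxylate | ClCS(=O)(=O)O[C@H]1C[C@H]2[C@@H](CCCC[C@H](OCOC)CCC)CCC[C@H]2N(C(=O)OC(C)(C)C)[C@H]1C
F7 | step 10 | cesium (2E,4E)-octa-2,4-dienoate | CCC/C=C/C=C/C(=O)[O-].[Cs+]
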